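## Retrosynthetic overview

1. C12–C13 is cut last: a ligand-controlled Ni/Cr alkenylation of a C12 aldehyde with 3-bromofuran-2(5H)-one brings in the butenolide intact and sets C12.
2. Ring A decoration: the C3 carbinol comes from hydride reduction; C4 (CH3/CH2OH) and the trans ring fusion come from reductive hydroxymethylation of a 4-methyl-Δ4-3-ketone; C8=CH2 comes from a Wittig reaction on a C8 ketone.
3. Key step, ring B: ring expansion of a hydrindane cyclopentanol by 1,2-shift of the quaternary C10 from C8 to the β-carbon (C9) of an enal, giving the C8 ketone, the C9 stereocentre and the C11–C12 aldehyde arm in one operation.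
4. The rearrangement substrate comes from an (R)-configured methyl Hajos–Parrish-type enedione plus propargyl alcohol; the enedione comes from 2-methylcyclopentane-1,3-dione and ethyl vinyl ketone.
5. Ring order: cyclopentane (bought) → ring A (annulation) → ring B (five-to-six expansion) → butenolide appended last.

Assumption: labdane numbering (C1–C20) is used for every bicyclic compound (in the hydrindanes C8 = indane C1, C10 = indane C7a), and the target SMILES is read as the (3R,4S,5S,9R,10S,12R) isomer, i.e. the C4 hydroxymethyl is equatorial and trans to the C10 methyl.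

## Route

Step 1
Reactants: 1 2-methylcyclopentane-1,3-dione; 2 pent-1-en-3-one (ethyl vinyl ketone)
Product: 4 (7aR)-4,7a-dimethyl-2,3,7,7a-tetrahydro-1H-indene-1,5(6H)-dione, via triketone 3 (not isolated)
Conditions: H2O, AcOH (cat.), 75 °C; concentrate; then D-phenylalanine (1.0 equiv), HClO4 (0.4 equiv), MeCN, reflux; one recrystallisation
Reagents that add atoms: none
Why: Michael addition followed by the Hajos–Parrish (Eder–Sauer–Wiechert) enamine aldol condensation, in which D-phenylalanine differentiates the two enantiotopic ring carbonyls and so sets the quaternary C10 as 7aR, the mirror image of the usual L-amino-acid product.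

Step 2
Reactants: 4 (7aR)-enedione; 5 prop-2-yn-1-ol
Product: 7 (1S,7aR)-1-hydroxy-1-(3-hydroxyprop-1-yn-1-yl)-4,7a-dimethyl-1,2,3,6,7,7a-hexahydro-5H-inden-5-one, via dilithium alkynide 6 (not isolated)
Conditions: 5 (1.5 equiv), n-BuLi (3.0 equiv), THF, −78 → 0 °C; LaCl3·2LiCl (1.0 equiv), −78 °C; then 4; aq NH4Cl
Reagents that add atoms: none
Why: Lanthanide-assisted 1,2-addition of a lithium acetylide to the saturated cyclopentanone, which is more electrophilic than the α-methylated conjugated ketone; attack anti to the angular methyl gives the 1S carbinol, a centre that is erased in step 4.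

Step 3
Reactants: 7 alkyne diol
Product: 8 (2E)-3-[(1S,7aR)-1-hydroxy-4,7a-dimethyl-5-oxo-2,3,5,6,7,7a-hexahydro-1H-inden-1-yl]prop-2-enal
Conditions: (η5-C9H7)RuCl(PPh3)2 (3 mol %), In(OTf)3 (3 mol %), camphorsulfonic acid (3 mol %), THF, 65 °C
Reagents that add atoms: none
Why: Ruthenium-catalysed redox isomerisation of a primary propargylic alcohol to the (E)-enal; the tertiary carbinol has no carbinol hydrogen and cannot isomerise, and the E geometry blocks lactol formation.

Step 4
Reactants: 8 γ-hydroxy enal
Product: 10 (1S,8aS)-1-(2,2-dimethoxyethyl)-5,8a-dimethyl-3,4,8,8a-tetrahydronaphthalene-2,6(1H,7H)-dione, via keto aldehyde 9 (not isolated)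
Conditions: morpholinium trifluoroacetate (20 mol %), toluene, 60 °C; then HC(OMe)3, MeOH, CeCl3·7H2O (10 mol %), 23 °C
Reagents that add atoms: trimethyl orthoformate, COC(OC)OC
Why: Proposed new method: an amine-catalysed vinylogous α-ketol (semipinacol) ring expansion of an unstrained γ-hydroxy enal, in which morpholine forms the (E)-iminium ion, the C8–C10 σ-bond antiperiplanar to the iminium π-system shifts to the electrophilic β-carbon C9 while the hydrogen-bonded tertiary hydroxyl collapses to the C8 ketone, the quaternary C10 migrating with retention in preference to the C7 methylene and onto the alkene face exposed in the rotamer that keeps C8–O syn to C9=C11 with the chain outside the bicycle (this fixes C9 with its side chain cis to the C10 methyl), after which enamine hydrolysis frees the aldehyde and CeCl3-catalysed acetalisation masks it selectively over the two ketones; the driving force is C=O formation plus relief of cyclopentane strain, and the closest known reaction types are the primary-amine-catalysed vinylogous α-ketol rearrangement of β-(1-hydroxycyclobutyl) enones and the D-homoannulation of 17-hydroxy-20-keto steroids.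

Step 5
Reactants: 10 dione acetal
Product: 11 (4aS,5R)-5-(2,2-dimethoxyethyl)-1,4a-dimethyl-6-methylidene-4,4a,5,6,7,8-hexahydronaphthalen-2(3H)-one
Conditions: Ph3PCH3Br (1.2 equiv), KN(SiMe3)2 (1.15 equiv), THF, −20 → 0 °C
Reagents that add atoms: methyltriphenylphosphonium bromide, C[P+](c1ccccc1)(c1ccccc1)c1ccccc1.[Br-]
Why: Wittig methylenation, in which the nucleophilic lithium-free ylide attacks the saturated C8 ketone much faster than the tetrasubstituted conjugated C3 ketone, and the low temperature leaves the adjacent C9 centre unepimerised.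

Step 6
Reactants: 11 methylene enone
Product: 13 (1S,4aS,5R,8aS)-5-(2,2-dimethoxyethyl)-1-(hydroxymethyl)-1,4a-dimethyl-6-methylideneoctahydronaphthalen-2(1H)-one, via lithium enolate 12 (not isolated)
Conditions: Li (2.2 equiv), NH3(l)/THF, t-BuOH (1.0 equiv), −78 °C; evaporate NH3; then monomeric CH2O in THF, −78 °C; aq NH4Cl
Reagents that add atoms: formaldehyde, C=O
Why: Stork reductive alkylation (dissolving-metal enone reduction, then aldol with formaldehyde): axial protonation at C5 gives the trans-decalin, and the regiodefined C3–C4 enolate is hydroxymethylated on the face anti to the axial C10 methyl, placing CH2OH equatorial (4S); the isolated alkene and the acetal are inert.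

Step 7
Reactants: 13 hydroxymethyl ketone
Product: 15 2-[(1R,4aS,5S,6R,8aS)-6-hydroxy-5-(hydroxymethyl)-5,8a-dimethyl-2-methylidenedecahydronaphthalen-1-yl]acetaldehyde, via diol acetal 14 (not isolated)
Conditions: NaBH4, MeOH, 0 °C; then 1 M aq HCl, THF, 0 → 23 °C
Reagents that add atoms: water, O
Why: Borohydride reduction with axial hydride delivery from the face opposite the axial C4 and C10 methyls gives the equatorial 3R alcohol, and mild acetal hydrolysis then unmasks the aldehyde without touching the exocyclic alkene.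

Step 8
Reactants: 15 dihydroxy aldehyde; 16 3-bromofuran-2(5H)-one
Product: 17 3-{(1R)-1-hydroxy-2-[(1R,4aS,5S,6R,8aS)-6-hydroxy-5-(hydroxymethyl)-5,8a-dimethyl-2-methylidenedecahydronaphthalen-1-yl]ethyl}furan-2(5H)-one (CNP0270153.3)
Conditions: CrCl2 (4 equiv), NiCl2 (2 mol %), N-{2-[(4S)-4-isopropyl-4,5-dihydro-1,3-oxazol-2-yl]-6-methylphenyl}methanesulfonamide (4.4 equiv), Et3N (4.4 equiv), THF, 23 °C
Reagents that add atoms: none
Why: Nozaki–Hiyama–Kishi coupling, in which NiCl2-catalysed activation of the C–Br bond and transmetalation give an alkenyl species of trivalent chromium that adds only to the aldehyde (free hydroxyls tolerated), the chiral sulfonamide ligand directing Si-face addition to give 12R (the ligand enantiomer is swapped if a test run shows the opposite sense).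

## Compound list

1 | 2-methylcyclopentane-1,3-dione | CC1C(=O)CCC1=O | starting material
2 | pent-1-en-3-one (ethyl vinyl ketone) | C=CC(=O)CC | starting material
3 | 2-methyl-2-(3-oxopentyl)cyclopentane-1,3-dione | CCC(=O)CCC1(C)C(=O)CCC1=O | intermediate
4 | (7aR)-4,7a-dimethyl-2,3,7,7a-tetrahydro-1H-indene-1,5(6H)-dione | CC1=C2CCC(=O)[C@]2(C)CCC1=O | intermediate
5 | prop-2-yn-1-ol (propargyl alcohol) | C#CCO | starting material
6 | dilithium 3-oxidoprop-1-yn-1-ide (C,O-dilithiated 5) | [Li]C#CCO[Li] | intermediate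
7 | (1S,7aR)-1-hydroxy-1-(3-hydroxyprop-1-yn-1-yl)-4,7a-dimethyl-1,2,3,6,7,7a-hexahydro-5H-inden-5-one | CC1=C2CC[C@](O)(C#CCO)[C@]2(C)CCC1=O | intermediate
8 | (2E)-3-[(1S,7aR)-1-hydroxy-4,7a-dimethyl-5-oxo-2,3,5,6,7,7a-hexahydro-1H-inden-1-yl]prop-2-enal | CC1=C2CC[C@](O)(/C=C/C=O)[C@]2(C)CCC1=O | intermediate
9 | 2-[(1S,8aS)-5,8a-dimethyl-2,6-dioxo-1,2,3,4,6,7,8,8a-octahydronaphthalen-1-yl]acetaldehyde | O=C1CCC2=C(C)C(=O)CC[C@@]2(C)[C@@H]1CC=O | intermediate
10 | (1S,8aS)-1-(2,2-dimethoxyethyl)-5,8a-dimethyl-3,4,8,8a-tetrahydronaphthalene-2,6(1H,7H)-dione | O=C1CCC2=C(C)C(=O)CC[C@@]2(C)[C@@H]1CC(OC)OC | intermediate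
11 | (4aS,5R)-5-(2,2-dimethoxyethyl)-1,4a-dimethyl-6-methylidene-4,4a,5,6,7,8-hexahydronaphthalen-2(3H)-one | C=C1CCC2=C(C)C(=O)CC[C@@]2(C)[C@@H]1CC(OC)OC | intermediate
12 | lithium (4aS,5R,8aS)-5-(2,2-dimethoxyethyl)-1,4a-dimethyl-6-methylidene-3,4,4a,5,6,7,8,8a-octahydronaphthalen-2-olate | C=C1CC[C@@H]2C(C)=C(O[Li])CC[C@@]2(C)[C@@H]1CC(OC)OC | intermediate
13 | (1S,4aS,5R,8aS)-5-(2,2-dimethoxyethyl)-1-(hydroxymethyl)-1,4a-dimethyl-6-methylideneoctahydronaphthalen-2(1H)-one | C=C1CC[C@@H]2[C@@](C)(CO)C(=O)CC[C@@]2(C)[C@@H]1CC(OC)OC | intermediate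
14 | (1S,2R,4aS,5R,8aS)-5-(2,2-dimethoxyethyl)-1-(hydroxymethyl)-1,4a-dimethyl-6-methylidenedecahydronaphthalen-2-ol | C=C1CC[C@@H]2[C@@](C)(CO)[C@H](O)CC[C@@]2(C)[C@@H]1CC(OC)OC | intermediate
15 | 2-[(1R,4aS,5S,6R,8aS)-6-hydroxy-5-(hydroxymethyl)-5,8a-dimethyl-2-methylidenedecahydronaphthalen-1-yl]acetaldehyde | C=C1CC[C@@H]2[C@@](C)(CO)[C@H](O)CC[C@@]2(C)[C@@H]1CC=O | intermediate
16 | 3-bromofuran-2(5H)-one | O=C1OCC=C1Br | starting material
17 | 3-{(1R)-1-hydroxy-2-[(1R,4aS,5S,6R,8aS)-6-hydroxy-5-(hydroxymethyl)-5,8a-dimethyl-2-methylidenedecahydronaphthalen-1-yl]ethyl}furan-2(5H)-one | C=C1CC[C@@H]2[C@@](C)(CO)[C@H](O)CC[C@@]2(C)[C@@H]1C[C@@H](O)C1=CCOC1=O | target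

## Step count and risk

Total step count: 8. Longest linear sequence: 8 steps (1 + 2 → 17); the other building blocks 5 and 16 are used as bought.

**Ring expansion of step 4 (most uncertain).** The cyclopentanol is unstrained, so the shift may be slow. The C7 methylene could migrate instead of C10. Isomerisation of the iminium ion to the Z form would open a path to a spiro-dihydrofuran and then a ring-fused furan. The 1,4-keto aldehyde 9 can undergo intramolecular aldol closure if it is not acetalised promptly. The C9 configuration rests on kinetic control, because the two C9 epimers of the Δ4-8-ketone are expected to be close in energy. The fallback uses the established β-hydroxy-selenide pinacol-type ring enlargement; it sets out from 4 and returns at 10: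
- 3,3-dimethoxy-1,1-bis(phenylselanyl)propane F3 is made from commercial 1,1,3,3-tetramethoxypropane and benzeneselenol with ZnCl2.
- Se/Li exchange with n-BuLi at −78 °C gives [3,3-dimethoxy-1-(phenylselanyl)propyl]lithium F4.
- F4 adds to the C8 ketone of 4 to give the β-hydroxy selenide (1R,7aR)-1-[3,3-dimethoxy-1-(phenylselanyl)propyl]-1-hydroxy-4,7a-dimethyl-1,2,3,6,7,7a-hexahydro-5H-inden-5-one F5.
- AgBF4 on basic Al2O3 in CH2Cl2 activates selenium and the more substituted C10 migrates to C9 with loss of the selenolate. This gives 10 together with its C9 epimer (1R,8aS)-1-(2,2-dimethoxyethyl)-5,8a-dimethyl-3,4,8,8a-tetrahydronaphthalene-2,6(1H,7H)-dione F6, which is separated, re-equilibrated with DBU and recycled.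

**Chemoselective alkynylation of step 2.** The acetylide may add to the conjugated carbonyl or simply enolise the substrate. The fallback sets out from 4 and returns at 7:
- Condensation of 4 with pyrrolidine (toluene, Dean–Stark) masks only the conjugated ketone as the dienamine (7aR)-4,7a-dimethyl-5-(pyrrolidin-1-yl)-2,6,7,7a-tetrahydro-1H-inden-1-one F1; the neopentyl cyclopentanone does not form an enamine, as with 17-keto steroids.
- Addition of 6 can then occur only at C8, giving (1S,7aR)-1-(3-hydroxyprop-1-yn-1-yl)-4,7a-dimethyl-5-(pyrrolidin-1-yl)-2,6,7,7a-tetrahydro-1H-inden-1-ol F2.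
- Buffered hydrolysis (AcOH/NaOAc/H2O) restores the enone and gives 7.

**Ni/Cr coupling of step 8.** The α-bromo butenolide may be reduced rather than coupled, and ligand control at C12 may be modest because the nearest ring stereocentre is remote. The fallback sets out from 15 and returns at 17: a Morita–Baylis–Hillman reaction of 15 with commercial furan-2(5H)-one (trialkylphosphine catalyst, phenol co-catalyst, THF), which tolerates the free hydroxyls. It forms the same C12–C13 bond without stereocontrol, giving 17 together with its 12S epimer 3-{(1S)-1-hydroxy-2-[(1R,4aS,5S,6R,8aS)-6-hydroxy-5-(hydroxymethyl)-5,8a-dimethyl-2-methylidenedecahydronaphthalen-1-yl]ethyl}furan-2(5H)-one F7, and the two are separated by chromatography.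

## Further compounds

F1 | step 2 | (7aR)-4,7a-dimethyl-5-(pyrrolidin-1-yl)-2,6,7,7a-tetrahydro-1H-inden-1-one | CC1=C(N3CCCC3)CC[C@@]4(C)C(=O)CC=C14
F2 | step 2 | (1S,7aR)-1-(3-hydroxyprop-1-yn-1-yl)-4,7a-dimethyl-5-(pyrrolidin-1-yl)-2,6,7,7a-tetrahydro-1H-inden-1-ol | CC1=C(N3CCCC3)CC[C@@]4(C)[C@@](O)(C#CCO)CC=C14
F3 | step 4 | 3,3-dimethoxy-1,1-bis(phenylselanyl)propane | COC(OC)CC([Se]c1ccccc1)[Se]c1ccccc1
F4 | step 4 | [3,3-dimethoxy-1-(phenylselanyl)propyl]lithium | [Li]C(CC(OC)OC)[Se]c1ccccc1
F5 | step 4 | (1R,7aR)-1-[3,3-dimethoxy-1-(phenylselanyl)propyl]-1-hydroxy-4,7a-dimethyl-1,2,3,6,7,7a-hexahydro-5H-inden-5-one | CC1=C2CC[C@](O)(C(CC(OC)OC)[Se]c3ccccc3)[C@]2(C)CCC1=O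
F6 | step 4 | (1R,8aS)-1-(2,2-dimethoxyethyl)-5,8a-dimethyl-3,4,8,8a-tetrahydronaphthalene-2,6(1H,7H)-dione | O=C1CCC2=C(C)C(=O)CC[C@@]2(C)[C@H]1CC(OC)OC
F7 | step 8 | 3-{(1S)-1-hydroxy-2-[(1R,4aS,5S,6R,8aS)-6-hydroxy-5-(hydroxymethyl)-5,8a-dimethyl-2-methylidenedecahydronaphthalen-1-yl]ethyl}furan-2(5H)-one | C=C1CC[C@@H]2[C@@](C)(CO)[C@H](O)CC[C@@]2(C)[C@@H]1C[C@H](O)C1=CCOC1=O
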